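Ring A is made first and carries the stereochemical information. The key step exploits ring A, where quaternary C4 holds its oxygenated arm C19 axial, on the face opposite to the C2 oxygen (a 1,3-trans pair), and where the next atom, C5, carries C6. A copper-bound silylmethyl group is delivered to C4 of (S)-5-silyloxy-3-methylcyclohex-2-enone from the face remote from the silyl ether. Allyl bromide then captures the enolate at C5, so C4–C19 and C5–C6 arise in one operation. Capture is trans to the new arm, so C5 is reset later by kinetic protonation. The ketone carbon (C10) then receives C20, a β-keto ester closes ring B, and a Z-vinyl iodide delivers C13–C16.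

Key step: step 7

Convention: labdane numbering is used throughout; β is the face of C20 and C19, α the face of H5, H9 and the C2 and C7 oxygens.
Assumption: the lipase acylates the carbinol of 2 that is R when the silyloxy-bearing ring arm counts as the large group (the usual sense for secondary alcohols). If the sense were opposite, hydrolysis of the meso diacetate with the same enzyme would lead to 3.

Step 1
Reactants: 1 cis,cis-cyclohexane-1,3,5-triol
Product: 2 cis,cis-5-(tert-butyldiphenylsilyloxy)cyclohexane-1,3-diol (meso)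
Conditions: TBDPSCl (1 equiv), imidazole, DMF, 0 °C to rt
Reagents that add atoms: tert-butyl(chloro)diphenylsilane, CC(C)(C)[Si](Cl)(c1ccccc1)c1ccccc1
Why: Silyl ether formation with one equivalent of a bulky chloride on a triol with three equivalent hydroxyls should stop largely at the mono ether, a meso diol, and the acid-stable TBDPS group is chosen because steps 9, 10, 13 and 16 are acidic.

Step 2
Reactants: 2 cis,cis-5-(tert-butyldiphenylsilyloxy)cyclohexane-1,3-diol
Product: 3 (1R,3S,5S)-3-(tert-butyldiphenylsilyloxy)-5-hydroxycyclohexyl acetate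
Conditions: lipase (Alcaligenes sp. or Candida antarctica B), vinyl acetate, MTBE, rt
Reagents that add atoms: vinyl acetate, C=COC(C)=O
Why: Irreversible lipase-catalysed transesterification desymmetrises the meso diol and sets the only reagent-controlled stereocentre of the route (C2 of the target).

Step 3
Reactants: 3 (1R,3S,5S)-3-(tert-butyldiphenylsilyloxy)-5-hydroxycyclohexyl acetate
Product: 5 (R)-5-(tert-butyldiphenylsilyloxy)cyclohex-2-en-1-one, via β-acetoxy ketone 4 (not isolated)
Conditions: Dess–Martin periodinane, CH2Cl2, 0 °C; then Et3N, 0 °C to rt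
Reagents that add atoms: none
Why: Dess–Martin oxidation gives a β-acetoxy ketone that loses acetic acid by E1cB elimination under mild amine base far faster than it loses silanol, so the silyloxy stereocentre stays untouched.

Step 4
Reactants: 5 (R)-5-(tert-butyldiphenylsilyloxy)cyclohex-2-en-1-one
Product: 6 (5R)-5-(tert-butyldiphenylsilyloxy)-1-methylcyclohex-2-en-1-ol (both C1 epimers)
Conditions: MeLi, Et2O, −78 °C
Reagents that add atoms: methyllithium, [Li]C
Why: 1,2-Addition of methyllithium at low temperature outruns enolisation and brings in C18, and the new carbinol configuration is erased in step 5.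

Step 5
Reactants: 6 (5R)-5-(tert-butyldiphenylsilyloxy)-1-methylcyclohex-2-en-1-ol
Product: 7 (S)-5-(tert-butyldiphenylsilyloxy)-3-methylcyclohex-2-en-1-one
Conditions: PCC, NaOAc, 4 Å MS, CH2Cl2, rt
Reagents that add atoms: pyridinium chlorochromate, [O-][Cr](=O)(=O)Cl.c1cc[nH+]cc1
Why: Babler–Dauben oxidative transposition ([3,3] shift of the allylic chromate, then oxidation) moves the carbonyl to the former β-carbon, which leaves the stereocentre in place and only changes its descriptor from R to S.

Step 6
Reactants: 8 (chloromethyl)dimethylphenylsilane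
Product: 9 [(dimethylphenylsilyl)methyl]magnesium chloride (THF solution)
Conditions: Mg turnings, cat. 1,2-dibromoethane, THF, reflux
Reagents that add atoms: magnesium, [Mg]
Why: Magnesium insertion into a primary α-silyl chloride is a standard Grignard formation.

Step 7
Reactants: 7 (S)-5-(tert-butyldiphenylsilyloxy)-3-methylcyclohex-2-en-1-one; 9 [(dimethylphenylsilyl)methyl]magnesium chloride; 10 allyl bromide
Product: 13 (2R,3S,5S)-2-allyl-5-(tert-butyldiphenylsilyloxy)-3-[(dimethylphenylsilyl)methyl]-3-methylcyclohexan-1-one, via trimethylsilyl enol ether 11 (not isolated), via lithium enolate 12 (not isolated)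
Conditions: 9, CuBr·SMe2 (10 mol%), TMSCl, HMPA, THF, −78 °C; pentane/Et3N filtration and solvent exchange; MeLi, THF, 0 °C; 10, DMPU, −78 to −30 °C
Reagents that add atoms: [(dimethylphenylsilyl)methyl]magnesium chloride (9), C[Si](C)(C[Mg]Cl)c1ccccc1; allyl bromide (10), C=CCBr
Why: Copper-catalysed, chlorosilane-accelerated conjugate addition (π-complexation, C–Cu bond formation at the β-carbon C4, reductive elimination) gives 11, methyllithium releases the regiodefined enolate 12, and SN2 capture by allyl bromide forms C5–C6; the closest known type is three-component enone coupling with a silylmethyl group as hydroxymethyl equivalent. No ring is closed. C4 is controlled by C2: in the half-chair with the silyl ether pseudoequatorial, the stereoelectronically preferred axial attack comes from the face anti to it, so C19 becomes β and axial and the resident methyl becomes C18. C5 is controlled by the new axial arm, because the electrophile enters antiperiplanar to it, which should give the 5α-allyl (5-epi) ketone; equilibration next to a quaternary carbon has no reliable bias and risks loss of silanolate, so this centre is not relied on and is erased and reset in steps 10 and 11. The step therefore needs only facial selectivity at C4 and regiochemical integrity of the enolate, which are secured by the bulky C2 silyl ether, by trapping as 11 and by alkylation below −30 °C.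

Step 8
Reactants: 13 ring A ketone (5α-allyl)
Product: 14 ring A hydroxy ketone (as 13, with 5α-(3-hydroxypropyl) in place of allyl)
Conditions: 9-BBN, THF, 0 °C to rt; H2O2, pH 7 buffer
Reagents that add atoms: hydrogen peroxide, OO
Why: Anti-Markovnikov hydroboration–oxidation of the monosubstituted alkene is much faster than reduction of the hindered ketone, and any over-reduced carbinol is returned to the ketone in step 9.

Step 9
Reactants: 14 ring A hydroxy ketone
Product: 15 ring A keto acid (C6–C7–C8O2H chain on C5)
Conditions: Jones reagent, acetone, 0 °C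
Reagents that add atoms: water (through the aldehyde hydrate), O
Why: Jones oxidation takes the primary alcohol through the aldehyde hydrate to the acid, and the TBDPS ether and the arylsilane tolerate the brief acidic exposure.

Step 10
Reactants: 15 ring A keto acid
Product: 16 enol δ-lactone (C5=C10, O on C10, lactone carbonyl C8)
Conditions: (CF3CO)2O, CH2Cl2, 0 °C to rt
Reagents that add atoms: none
Why: Enol lactonisation of a δ-keto acid through its mixed anhydride, equilibrated by the liberated acid, should favour the endocyclic tetrasubstituted C5=C10 isomer, which erases C5 so that both C5 epimers converge.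

Step 11
Reactants: 16 enol δ-lactone; 17 allyl acetate
Product: 18 allyl β-keto ester of the ring A ketone with natural C5 (5αH, C6 equatorial)
Conditions: 17, LDA (2.2 equiv each), THF, −78 °C; add 16; AcOH/THF quench at −78 °C
Reagents that add atoms: allyl acetate (17), CC(=O)OCC=C
Why: Claisen-type acylation of the ester enolate by the enol lactone (an active ester) forms C8–C9 and releases the C5=C10 ketone enolate regiospecifically, and its kinetic C-protonation at −78 °C occurs axially, anti to the axial C19 arm, which sets 5αH.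

Step 12
Reactants: 18 allyl β-keto ester ketone
Product: 19 tertiary carbinol (C10–OH, C10–CH3 = C20; C10 epimers)
Conditions: LiHMDS (1.05 equiv), THF, −78 °C; then MeLi/CeCl3, −78 °C
Reagents that add atoms: methyllithium, [Li]C
Why: With the β-keto ester masked as its lithium enolate, the weakly basic organocerium reagent adds 1,2 to the only free ketone (carbonyl addition), and the carbinol configuration is irrelevant because C10 is ionised next.

Step 13
Reactants: 19 tertiary carbinol
Product: 20 trans-decalin β-keto ester (C8 ketone, 9β-CO2allyl, 9αH, 10β-methyl)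
Conditions: SnCl4, CH2Cl2, −78 to −10 °C
Reagents that add atoms: none
Why: Lewis acid ionisation of the carbinol and capture of the C10 cation by the chelated β-keto ester enol is the known cation–enol cyclisation of olefinic β-keto esters (six-membered ring, C9–C10 bond); a chair transition state with C6 equatorial lets C9 attack the α face, away from axial C19, so C20 ends β-axial (trans-decalin) and the enolisable C9 ester settles equatorial.

Step 14
Reactants: 20 trans-decalin β-keto ester; 21 methyl bromoacetate
Product: 22 C9-quaternary keto diester (9α-CH2CO2Me, 9β-CO2allyl)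
Conditions: Cs2CO3, DMF, 0 °C to rt
Reagents that add atoms: methyl bromoacetate (21), COC(=O)CBr
Why: C-Alkylation of the caesium β-keto ester enolate with a reactive α-halo ester (acetoacetic ester alkylation) installs C11–C12 from the open α face, and the C9 configuration formed here is reset in step 15.

Step 15
Reactants: 22 C9-quaternary keto diester
Product: 23 methyl 2α-(tert-butyldiphenylsilyloxy)-19-(dimethylphenylsilyl)-8-oxo-13,14,15,16,17-pentanorlabdan-12-oate (9αH)
Conditions: Pd(PPh3)4 (5 mol%), HCO2H, Et3N, THF, rt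
Reagents that add atoms: none
Why: Palladium-catalysed deallylation with formate (Tsuji decarboxylation of an allyl β-keto ester) gives the C8=C9 enol(ate) under neutral conditions at room temperature, and its kinetic protonation from the α face, anti to axial C20, sets 9αH with the side arm β-equatorial.

Step 16
Reactants: 23 silyl keto ester
Product: 24 methyl 2α-(tert-butyldiphenylsilyloxy)-19-hydroxy-8-oxo-13,14,15,16,17-pentanorlabdan-12-oate
Conditions: Hg(OAc)2, AcOOH, AcOH, rt
Reagents that add atoms: peracetic acid, CC(=O)OO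
Why: Fleming–Tamao oxidation (mercuridesilylation of the phenyl group, then peracid-induced shift of carbon from silicon to oxygen) is placed at a stage with no alkene present and unmasks C19–OH, while the hindered ketone should resist Baeyer–Villiger oxidation during the short exposure.

Step 17
Reactants: 24 hydroxy keto ester
Product: 25 methyl 2α-(tert-butyldiphenylsilyloxy)-19-hydroxy-13,14,15,16-tetranorlabd-8(17)-en-12-oate
Conditions: Zn, CH2Br2, TiCl4 (pre-formed reagent), THF/CH2Cl2, 0 °C to rt
Reagents that add atoms: dibromomethane, BrCBr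
Why: Lombardo methylenation is non-basic, so the epimerisable C9 centre and the ester are left untouched while C8=C17 is formed.

Step 18
Reactants: 25 hydroxy alkene ester
Product: 26 2α-(tert-butyldiphenylsilyloxy)-13,14,15,16-tetranorlabd-8(17)-ene-12,19-diol
Conditions: DIBAL-H, CH2Cl2, −78 to 0 °C; Rochelle salt
Reagents that add atoms: none
Why: DIBAL-H reduction of the methyl ester to the primary alcohol is standard, and the free C19 hydroxyl only consumes one extra equivalent of hydride.

Step 19
Reactants: 26 diol
Product: 27 12-iodo-2α-(tert-butyldiphenylsilyloxy)-13,14,15,16-tetranorlabd-8(17)-en-19-ol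
Conditions: I2, PPh3, imidazole, CH2Cl2, 0 °C
Reagents that add atoms: iodine, II
Why: In the Appel-type iodination only the unhindered C12 alkoxyphosphonium salt can undergo SN2 displacement, because the C19 carbinol is neopentyl and axial.

Step 20
Reactants: 27 iodo alcohol
Product: 28 12-iodo-2α-(tert-butyldiphenylsilyloxy)-13,14,15,16-tetranorlabd-8(17)-en-19-yl acetate
Conditions: Ac2O, Et3N, DMAP, CH2Cl2, rt
Reagents that add atoms: acetic anhydride, CC(=O)OC(C)=O
Why: DMAP-catalysed acylation esterifies even the neopentyl C19 alcohol and leaves the primary iodide alone.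

Step 21
Reactants: 29 but-2-yn-1-ol
Product: 30 (Z)-3-iodobut-2-en-1-ol
Conditions: Red-Al, THF, 0 °C to rt; then I2, −78 °C
Reagents that add atoms: iodine, II
Why: Hydroxyl-directed trans-hydroalumination places aluminium on C3 within a five-membered chelate, and iodinolysis with retention gives the Z-vinyl iodide that fixes the C13=C14 geometry.

Step 22
Reactants: 30 (Z)-3-iodobut-2-en-1-ol
Product: 31 (Z)-3-iodobut-2-enyl acetate
Conditions: Ac2O, pyridine, CH2Cl2, 0 °C to rt
Reagents that add atoms: acetic anhydride, CC(=O)OC(C)=O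
Why: Simple acetylation installs the final C15 ester before the coupling.

Step 23
Reactants: 28 iodo acetate; 31 (Z)-3-iodobut-2-enyl acetate
Product: 33 2α-(tert-butyldiphenylsilyloxy)labda-8(17),13Z-diene-15,19-diyl diacetate, via alkylzinc iodide 32 (not isolated)
Conditions: activated Zn, LiCl, THF, 40 °C; then 31, PdCl2(dppf) (5 mol%), rt
Reagents that add atoms: (Z)-3-iodobut-2-enyl acetate (31), C/C(I)=C/COC(C)=O
Why: Zinc insertion into the primary iodide tolerates esters, and Negishi sp3–sp2 coupling keeps the alkene geometry because oxidative addition to the vinyl iodide is far faster than ionisation of the allylic acetate.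

Step 24
Reactants: 33 silyl ether diacetate
Product: 34 2α-(tert-butyldiphenylsilyloxy)-7α-hydroxylabda-8(17),13Z-diene-15,19-diyl diacetate
Conditions: SeO2 (0.3 equiv), t-BuOOH, CH2Cl2, 0 °C to rt
Reagents that add atoms: selenium dioxide (oxygen carrier), O=[Se]=O; tert-butyl hydroperoxide (terminal oxygen source), CC(C)(C)OO
Why: Selenium dioxide allylic hydroxylation (ene reaction at C17, then [2,3]-sigmatropic shift) removes the axial 7α hydrogen and delivers oxygen to the α face of C7, and the exocyclic 1,1-disubstituted alkene should react before the C13 alkene, which is deactivated by its allylic acetate.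

Step 25
Reactants: 34 7α-hydroxy silyl ether
Product: 35 2α,7α-dihydroxylabda-8(17),13Z-diene-15,19-diyl diacetate (target)
Conditions: HF·pyridine, pyridine, THF, 0 °C to rt
Reagents that add atoms: none
Why: Fluoride-mediated silyl ether cleavage under buffered conditions spares both acetates, the allylic alcohol and the exocyclic alkene.

Compound list
1 | cis,cis-cyclohexane-1,3,5-triol | O[C@@H]1C[C@H](O)C[C@H](O)C1 | starting material
2 | cis,cis-5-(tert-butyldiphenylsilyloxy)cyclohexane-1,3-diol (meso) | O[C@@H]1C[C@H](O)C[C@H](O[Si](c2ccccc2)(c2ccccc2)C(C)(C)C)C1 | intermediate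
3 | (1R,3S,5S)-3-(tert-butyldiphenylsilyloxy)-5-hydroxycyclohexyl acetate | CC(=O)O[C@@H]1C[C@H](O)C[C@H](O[Si](c2ccccc2)(c2ccccc2)C(C)(C)C)C1 | intermediate
4 | cis-3-acetoxy-5-(tert-butyldiphenylsilyloxy)cyclohexanone (configuration as in 3) | CC(=O)O[C@@H]1CC(=O)C[C@H](O[Si](c2ccccc2)(c2ccccc2)C(C)(C)C)C1 | intermediate
5 | (R)-5-(tert-butyldiphenylsilyloxy)cyclohex-2-en-1-one | O=C1C=CC[C@@H](O[Si](c2ccccc2)(c2ccccc2)C(C)(C)C)C1 | intermediate
6 | (5R)-5-(tert-butyldiphenylsilyloxy)-1-methylcyclohex-2-en-1-ol (C1 epimers) | CC1(O)C=CC[C@@H](O[Si](c2ccccc2)(c2ccccc2)C(C)(C)C)C1 | intermediate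
7 | (S)-5-(tert-butyldiphenylsilyloxy)-3-methylcyclohex-2-en-1-one | O=C1C=C(C)C[C@H](O[Si](c2ccccc2)(c2ccccc2)C(C)(C)C)C1 | intermediate
8 | (chloromethyl)dimethylphenylsilane | C[Si](C)(CCl)c1ccccc1 | starting material
9 | [(dimethylphenylsilyl)methyl]magnesium chloride | C[Si](C)(C[Mg]Cl)c1ccccc1 | intermediate
10 | allyl bromide | C=CCBr | starting material
11 | ring A trimethylsilyl enol ether (C5=C10; 2α-OTBDPS; C19 β, C18 α) | C[Si](C)(C)OC1=C[C@@](C)(C[Si](C)(C)c2ccccc2)C[C@H](O[Si](c2ccccc2)(c2ccccc2)C(C)(C)C)C1 | intermediate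
12 | ring A lithium enolate (C5=C10) | [Li]OC1=C[C@@](C)(C[Si](C)(C)c2ccccc2)C[C@H](O[Si](c2ccccc2)(c2ccccc2)C(C)(C)C)C1 | intermediate
13 | (2R,3S,5S)-2-allyl-5-(tert-butyldiphenylsilyloxy)-3-[(dimethylphenylsilyl)methyl]-3-methylcyclohexan-1-one (C10 = carbonyl; allyl 5α) | C=CC[C@@H]1[C@@](C)(C[Si](C)(C)c2ccccc2)C[C@H](O[Si](c2ccccc2)(c2ccccc2)C(C)(C)C)CC1=O | intermediate
14 | ring A hydroxy ketone (5α-(3-hydroxypropyl)) | OCCC[C@@H]1[C@@](C)(C[Si](C)(C)c2ccccc2)C[C@H](O[Si](c2ccccc2)(c2ccccc2)C(C)(C)C)CC1=O | intermediate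
15 | ring A keto acid (5α-(2-carboxyethyl)) | OC(=O)CC[C@@H]1[C@@](C)(C[Si](C)(C)c2ccccc2)C[C@H](O[Si](c2ccccc2)(c2ccccc2)C(C)(C)C)CC1=O | intermediate
16 | enol δ-lactone (C5=C10) | O=C1CCC2=C(O1)C[C@@H](O[Si](c3ccccc3)(c3ccccc3)C(C)(C)C)C[C@]2(C)C[Si](C)(C)c1ccccc1 | intermediate
17 | allyl acetate | CC(=O)OCC=C | starting material
18 | allyl β-keto ester of the ring A ketone (5αH) | C=CCOC(=O)CC(=O)CC[C@H]1[C@@](C)(C[Si](C)(C)c2ccccc2)C[C@H](O[Si](c2ccccc2)(c2ccccc2)C(C)(C)C)CC1=O | intermediate
19 | tertiary carbinol at C10 (C10 epimers) | C=CCOC(=O)CC(=O)CC[C@H]1[C@@](C)(C[Si](C)(C)c2ccccc2)C[C@H](O[Si](c2ccccc2)(c2ccccc2)C(C)(C)C)CC1(C)O | intermediate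
20 | trans-decalin β-keto ester (8-oxo, 9β-CO2allyl, 9αH) | O=C1CC[C@H]2[C@@](C)(C[Si](C)(C)c3ccccc3)C[C@H](O[Si](c3ccccc3)(c3ccccc3)C(C)(C)C)C[C@]2(C)[C@H]1C(=O)OCC=C | intermediate
21 | methyl bromoacetate | COC(=O)CBr | starting material
22 | C9-quaternary keto diester (9α-CH2CO2Me, 9β-CO2allyl) | O=C1CC[C@H]2[C@@](C)(C[Si](C)(C)c3ccccc3)C[C@H](O[Si](c3ccccc3)(c3ccccc3)C(C)(C)C)C[C@]2(C)[C@@]1(CC(=O)OC)C(=O)OCC=C | intermediate
23 | methyl 2α-(TBDPSO)-19-(dimethylphenylsilyl)-8-oxo-13,14,15,16,17-pentanorlabdan-12-oate | O=C1CC[C@H]2[C@@](C)(C[Si](C)(C)c3ccccc3)C[C@H](O[Si](c3ccccc3)(c3ccccc3)C(C)(C)C)C[C@]2(C)[C@H]1CC(=O)OC | intermediate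
24 | methyl 2α-(TBDPSO)-19-hydroxy-8-oxo-13,14,15,16,17-pentanorlabdan-12-oate | O=C1CC[C@H]2[C@@](C)(CO)C[C@H](O[Si](c3ccccc3)(c3ccccc3)C(C)(C)C)C[C@]2(C)[C@H]1CC(=O)OC | intermediate
25 | methyl 2α-(TBDPSO)-19-hydroxy-13,14,15,16-tetranorlabd-8(17)-en-12-oate | C=C1CC[C@H]2[C@@](C)(CO)C[C@H](O[Si](c3ccccc3)(c3ccccc3)C(C)(C)C)C[C@]2(C)[C@H]1CC(=O)OC | intermediate
26 | 2α-(TBDPSO)-13,14,15,16-tetranorlabd-8(17)-ene-12,19-diol | C=C1CC[C@H]2[C@@](C)(CO)C[C@H](O[Si](c3ccccc3)(c3ccccc3)C(C)(C)C)C[C@]2(C)[C@H]1CCO | intermediate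
27 | 12-iodo-2α-(TBDPSO)-13,14,15,16-tetranorlabd-8(17)-en-19-ol | C=C1CC[C@H]2[C@@](C)(CO)C[C@H](O[Si](c3ccccc3)(c3ccccc3)C(C)(C)C)C[C@]2(C)[C@H]1CCI | intermediate
28 | 12-iodo-2α-(TBDPSO)-13,14,15,16-tetranorlabd-8(17)-en-19-yl acetate | C=C1CC[C@H]2[C@@](C)(COC(C)=O)C[C@H](O[Si](c3ccccc3)(c3ccccc3)C(C)(C)C)C[C@]2(C)[C@H]1CCI | intermediate
29 | but-2-yn-1-ol | CC#CCO | starting material
30 | (Z)-3-iodobut-2-en-1-ol | C/C(I)=C/CO | intermediate
31 | (Z)-3-iodobut-2-enyl acetate | C/C(I)=C/COC(C)=O | intermediate
32 | C12 alkylzinc iodide derived from 28 | C=C1CC[C@H]2[C@@](C)(COC(C)=O)C[C@H](O[Si](c3ccccc3)(c3ccccc3)C(C)(C)C)C[C@]2(C)[C@H]1CC[Zn]I | intermediate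
33 | 2α-(TBDPSO)labda-8(17),13Z-diene-15,19-diyl diacetate | C=C1CC[C@H]2[C@@](C)(COC(C)=O)C[C@H](O[Si](c3ccccc3)(c3ccccc3)C(C)(C)C)C[C@]2(C)[C@H]1CC/C(C)=C\COC(C)=O | intermediate
34 | 2α-(TBDPSO)-7α-hydroxylabda-8(17),13Z-diene-15,19-diyl diacetate | C=C1[C@H](O)C[C@H]2[C@@](C)(COC(C)=O)C[C@H](O[Si](c3ccccc3)(c3ccccc3)C(C)(C)C)C[C@]2(C)[C@H]1CC/C(C)=C\COC(C)=O | intermediate
35 | 2α,7α-dihydroxylabda-8(17),13Z-diene-15,19-diyl diacetate (CNP0171158.2) | C=C1[C@H](O)C[C@H]2[C@@](C)(COC(C)=O)C[C@H](O)C[C@]2(C)[C@H]1CC/C(C)=C\COC(C)=O | target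

Total step count: 25. Longest linear sequence: 22 steps (steps 1–5, 7–20 and 23–25).

Steps most likely to fail

Step 7. Alkylation next to the new quaternary carbon may be slow. Enolate and product could then exchange protons, which would bring polyallylation, loss of regiochemical integrity and β-elimination of silanolate.
- Fallback: the two bond formations are separated, setting out from 7.
- The copper-catalysed addition is run alone and 11 is isolated.
- MeLi converts 11 into 12, which is O-acylated with allyl chloroformate to the allyl enol carbonate F1.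
- Pd(PPh3)4 then triggers decarboxylative (Tsuji) allylation through a regiodefined palladium enolate under neutral conditions.
- The sequence returns to the route at 13, where either C5 epimer is acceptable.

Step 13. After ionisation, proton loss may compete with ring closure. Oxygen rather than carbon of the enol may capture the cation, or the Lewis acid may attack the silyl ether.
- Fallback: a radical route sets out from 16 and also bypasses steps 11, 12, 14 and 15.
- Methanolysis (cat. NaOMe, MeOH, −40 °C, same kinetic protonation) gives the keto methyl ester F2.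
- Lombardo methylenation gives the exocyclic alkene F3.
- Iron-catalysed hydrogen atom transfer (Fe(acac)3, PhSiH3, EtOH) forms the C10 tertiary radical, which adds to dimethyl fumarate from the α face (Giese addition) to give the triester F4.
- Dieckmann condensation (KOt-Bu, THF) gives the bicyclic β-keto ester F5.
- Krapcho dealkoxycarbonylation (LiCl, wet DMSO, heat) returns to the route at 23.
- C9 is not controlled on this path, so the 9αH epimer would be separated and the other re-equilibrated.

Step 24. Oxidation at the allylic positions of the side-chain alkene, over-oxidation of the new carbinol, or incomplete facial selectivity may erode the late hydroxylation.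
- Fallback: the hydroxylation is moved in front of the coupling, setting out from 28, whose only alkene is C8=C17.
- SeO2/t-BuOOH gives the 7α-hydroxy iodo acetate F6.
- TESOTf/2,6-lutidine gives the triethylsilyl ether F7.
- Zinc insertion gives the alkylzinc iodide F8.
- Negishi coupling with 31 gives the bis-silyl ether diacetate F9.
- HF·pyridine removes both silyl groups and returns to the route at 35.

Further compounds
F1 | step 7 | allyl enol carbonate of the ring A ketone (C5=C10) | C=CCOC(=O)OC1=C[C@@](C)(C[Si](C)(C)c2ccccc2)C[C@H](O[Si](c2ccccc2)(c2ccccc2)C(C)(C)C)C1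
F2 | step 13 | ring A keto methyl ester (5αH) | COC(=O)CC[C@H]1[C@@](C)(C[Si](C)(C)c2ccccc2)C[C@H](O[Si](c2ccccc2)(c2ccccc2)C(C)(C)C)CC1=O
F3 | step 13 | ring A exocyclic alkene methyl ester (C10=CH2) | COC(=O)CC[C@H]1[C@@](C)(C[Si](C)(C)c2ccccc2)C[C@H](O[Si](c2ccccc2)(c2ccccc2)C(C)(C)C)CC1=C
F4 | step 13 | triester with quaternary C10 (C9 epimers) | COC(=O)CC[C@H]1[C@@](C)(C[Si](C)(C)c2ccccc2)C[C@H](O[Si](c2ccccc2)(c2ccccc2)C(C)(C)C)C[C@]1(C)C(CC(=O)OC)C(=O)OC
F5 | step 13 | bicyclic β-keto ester (8-oxo, 7-CO2Me; C7 and C9 epimers) | COC(=O)C1C[C@H]2[C@@](C)(C[Si](C)(C)c3ccccc3)C[C@H](O[Si](c3ccccc3)(c3ccccc3)C(C)(C)C)C[C@]2(C)C(CC(=O)OC)C1=O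
F6 | step 24 | 7α-hydroxy iodo acetate | C=C1[C@H](O)C[C@H]2[C@@](C)(COC(C)=O)C[C@H](O[Si](c3ccccc3)(c3ccccc3)C(C)(C)C)C[C@]2(C)[C@H]1CCI
F7 | step 24 | 7α-triethylsilyloxy iodo acetate | C=C1[C@H](O[Si](CC)(CC)CC)C[C@H]2[C@@](C)(COC(C)=O)C[C@H](O[Si](c3ccccc3)(c3ccccc3)C(C)(C)C)C[C@]2(C)[C@H]1CCI
F8 | step 24 | alkylzinc iodide derived from F7 | C=C1[C@H](O[Si](CC)(CC)CC)C[C@H]2[C@@](C)(COC(C)=O)C[C@H](O[Si](c3ccccc3)(c3ccccc3)C(C)(C)C)C[C@]2(C)[C@H]1CC[Zn]I
F9 | step 24 | 2α-TBDPS, 7α-TES bis-silyl ether of the target | C=C1[C@H](O[Si](CC)(CC)CC)C[C@H]2[C@@](C)(COC(C)=O)C[C@H](O[Si](c3ccccc3)(c3ccccc3)C(C)(C)C)C[C@]2(C)[C@H]1CC/C(C)=C\COC(C)=O
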